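(The numbers in the tables were computed with made-up constants; noise was put on by code.)

Early times come first in this flask: substrate and initiator are stirred under a held gas of which none is yet dissolved, and target is read in percent of the substrate charged.

in all of them: gas 4.5 mM (held)

| run | substrate | initiator | remark | time |
|---|---|---|---|---|
| epsilon | 0.050 M | 0.50 mM | run made earlier |  |
| eta | 0.050 M | 0.75 mM | run made earlier |  |
| gamma | 0.075 M | 1 mM | run made earlier |  |
| flask | 0.050 M | 1.0 mM |  | 12 h |

| epsilon: time / h | epsilon: target / % | eta: time / h | eta: target / % | gamma: time / h | gamma: target / % |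
|---|---|---|---|---|---|
| 1.00 | 1 | 1.00 | 0 | 2.50 | 6 |
| 3.00 | 7 | 3.00 | 9 | 5.00 | 15 |
| 6.00 | 15 | 6.00 | 18 | 8.00 | 17 |
| 8.00 | 21 | 8.00 | 22 | 10.0 | 18 |
| 12.0 | 26 | 12.0 | 31 | 12.0 | 23 |

(standard deviation of a reading: 1.5 percentage points)

- maple: doubling the transfer coefficient of the gas, all else as stated
- birch: doubling the saturation concentration of gas, all else as stated

- target at 12 h, in percent of the substrate charged
- the change that raises the amount of target at 12 h, in percent of the substrate charged most ("none" if none brings more than 2 percentage points) (maple / birch / none)
- amount of target at 12 h, in percent of the substrate charged, after maple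

- the numbers in the tables scatter by 1.5 percentage points (one standard deviation)
- at the start none of the gas is in solution

At 1.00 h the epsilon run shows 1% and the eta run 0%, yet they later climb by 1.06 mM h⁻¹ and 1.22 mM h⁻¹. The shortfall against those slopes reads as an induction period of 0.526 h and 1.00 h. We take the mean, 0.763 h, as the filling lifetime, the time constant with which transfer closes the gap between dissolved gas and saturation.

Next comes the rate. From epsilon to eta the target grows by 1.19 and the root of the initiator by 1.22, so we scale by that root. The amounts at 12 h, brought to the flask's initiator, are 18.4 mM, 17.9 mM and, from gamma with its larger substrate charge, taking the rate as zero order in substrate, 17.2 mM. Their mean, 17.8 mM, gives 35.7% for the flask, at a mean rate of 1.49 mM h⁻¹.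

Rate times lifetime over saturation is the depletion, the share by which dissolved gas stands below saturation: 25.2%, a quarter. If the rate is first order in dissolved gas, which no run tested, maple halves the lifetime, so the depletion, reckoned at the raised rate, falls to 14.4%, and the rate rises by a factor 1.14, to 40.8%, while birch raises it by a factor 2. We commit to birch.

The weak link is the lifetime: the readings behind it are 1% and 0%, with a scatter of 1.5 percentage points. Taking each run's lag separately brackets maple between 39.1% and 42.8%.

The forecast says 35% (from 31% to 38%), birch, and 39% after maple (from 34% to 45%), holding that “Doubling saturation would then nearly double the rate”.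

    initiator → 2 initiating radical (k = 1.70 × 10⁻⁵ s⁻¹)
    substrate + initiating radical → capped initiator + first chain carrier (k = 69000 M⁻¹ s⁻¹)
    reagent + first chain carrier ⇌ target + second chain carrier (K = 3.70, k = 37000 M⁻¹ s⁻¹)
    substrate + second chain carrier → by-product + first chain carrier (k = 7000 M⁻¹ s⁻¹)
    2 first chain carrier → ended chains A (k = 5.00 × 10⁸ M⁻¹ s⁻¹)
    2 second chain carrier → ended chains B (k = 1.00 × 10⁶ M⁻¹ s⁻¹)
    gas ⇌ reagent, rate k7*(csat - [reagent]) (kL = 3.50 × 10⁻⁴ s⁻¹)
    target → over-reaction product (k = 2.60 × 10⁻⁶ s⁻¹)

The flask gives 33.5%; birch adds 21 points against 4.8 points for maple, which reaches 38.3%. Reagent, the dissolved gas, stands at 71.6% of saturation at 6.00 h. The filling lifetime with this flask's mean rate, 1.40 mM h⁻¹, gives 76.3%. In the neighbour flask with 0.0017 M of initiator, target reaches 38.8%, and the same lifetime gives 72.6%. That neighbour flask holds 0.00348 M of reagent at 12.0 h, which is 77.4% of saturation.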